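The route rests on opening ring B (C5–C6–C7–C8–C9–C10) of the ent-labdane by a Diels–Alder disconnection at C5–C10 and C6–C7. An acyclic precursor carries a 2-silyloxy diene (C7=C8–C9=C10, with C20 and the C11–C15 chain already on a stereodefined tetrasubstituted C9=C10 alkene) and an (E)-enal dienophile (C5=C6), joined through C1–C3 and the preset quaternary C4. One intramolecular cycloaddition closes rings A and B, sets the trans ring fusion (C5, C10) from C4, and leaves a C8 enol ether, the retron of the C8 exocyclic methylene. The formyl group on C6 is a traceless activator.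

Key step: step 16

Remark: labdane numbering (C1–C20) is used for all intermediates; TBS = tert-butyldimethylsilyl, Ts = 4-methylbenzenesulfonyl; N-methoxy-N-methyl-3-oxobutanamide and (R)-methyl hydrogen 3-methylglutarate are assumed to be purchasable.

Step 1
Reactants: 1 geraniol
Product: 2 (2R,3R)-2,3-epoxygeraniol
Conditions: Ti(OiPr)4 (5 mol%), D-(−)-diethyl tartrate (6 mol%), t-BuOOH, 4 Å molecular sieves, CH2Cl2, −20 °C
Reagents that add atoms: tert-butyl hydroperoxide CC(C)(C)OO
Why: Sharpless asymmetric epoxidation of the allylic alcohol, in which the D-tartrate ligand should direct oxygen to the face that gives the (2R,3R)-epoxide while the remote trisubstituted alkene is left alone.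

Step 2
Reactants: 2 (2R,3R)-2,3-epoxygeraniol
Product: 3 TBS ether of (2R,3R)-2,3-epoxygeraniol
Conditions: TBSCl, imidazole, DMF, 0 °C to rt
Reagents that add atoms: tert-butyldimethylsilyl chloride CC(C)(C)[Si](C)(C)Cl
Why: routine silylation of the primary alcohol, needed for the next rearrangement, with no stereocenter touched.

Step 3
Reactants: 3 TBS ether of (2R,3R)-2,3-epoxygeraniol
Product: 4 (R)-2-{[(tert-butyldimethylsilyl)oxy]methyl}-2,6-dimethylhept-5-enal
Conditions: MABR [MeAl(OAr)2, Ar = 4-bromo-2,6-di-tert-butylphenyl] (20 mol%), CH2Cl2, −78 °C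
Reagents that add atoms: none
Why: organoaluminium-promoted epoxy silyl ether rearrangement (semipinacol type), in which the tertiary C–O bond ionises and the silyloxymethyl group migrates anti to it, so the epoxide chirality is transferred with inversion to the all-carbon quaternary centre (future C4, with C5 as CHO, C18 as CH2OTBS and C19 as CH3).

Step 4
Reactants: 4 (R)-2-{[(tert-butyldimethylsilyl)oxy]methyl}-2,6-dimethylhept-5-enal
Product: 5 (S)-tert-butyl[(2-ethenyl-2,6-dimethylhept-5-en-1-yl)oxy]dimethylsilane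
Conditions: Ph3PCH3Br, KN(SiMe3)2, THF, 0 °C to rt
Reagents that add atoms: methyltriphenylphosphonium bromide C[P+](c1ccccc1)(c1ccccc1)c1ccccc1.[Br-]
Why: Wittig methylenation of a non-enolisable α-quaternary aldehyde, which makes C5=C6 without risk to the quaternary centre.

Step 5
Reactants: 5 (S)-tert-butyl[(2-ethenyl-2,6-dimethylhept-5-en-1-yl)oxy]dimethylsilane
Product: 7 (S)-4-{[(tert-butyldimethylsilyl)oxy]methyl}-4-methylhex-5-en-1-ol, via hexenal 6 (not isolated)
Conditions: O3, CH2Cl2/MeOH, pyridine (trace), Sudan Red 7B as end-point indicator, −78 °C; then NaBH4, −78 to 0 °C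
Reagents that add atoms: ozone [O-][O+]=O
Why: chemoselective ozonolysis, the electron-rich trisubstituted alkene reacting well before the hindered monosubstituted vinyl group, with borohydride reduction in the same flask to the C1 alcohol.

Step 6
Reactants: 7 (S)-4-{[(tert-butyldimethylsilyl)oxy]methyl}-4-methylhex-5-en-1-ol
Product: 8 (S)-tert-butyl[(2-ethenyl-5-iodo-2-methylpentyl)oxy]dimethylsilane
Conditions: I2, PPh3, imidazole, CH2Cl2, 0 °C to rt
Reagents that add atoms: iodine II
Why: Appel-type iodination of the unhindered primary alcohol by SN2 displacement of the oxyphosphonium group.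

Step 7
Reactants: 9 (R)-methyl hydrogen 3-methylglutarate
Product: 10 1-tert-butyl 5-methyl (S)-3-methylpentanedioate
Conditions: isobutene (excess), H2SO4 (cat.), CH2Cl2, sealed vessel, rt
Reagents that add atoms: 2-methylpropene CC(C)=C
Why: acid-catalysed addition of the carboxylic acid to isobutene gives the tert-butyl ester (future C15) without touching the stereocenter (future C13).

Step 8
Reactants: 10 1-tert-butyl 5-methyl (S)-3-methylpentanedioate
Product: 11 tert-butyl (S)-5-hydroxy-3-methylpentanoate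
Conditions: LiBH4, THF, 0 °C to rt
Reagents that add atoms: none
Why: chemoselective hydride reduction of the methyl ester, the hindered tert-butyl ester being much slower.

Step 9
Reactants: 11 tert-butyl (S)-5-hydroxy-3-methylpentanoate
Product: 12 tert-butyl (R)-5-iodo-3-methylpentanoate
Conditions: I2, PPh3, imidazole, CH2Cl2, 0 °C
Reagents that add atoms: iodine II
Why: Appel-type iodination of the primary alcohol (C11); the descriptor changes only because iodine changes the priorities.

Step 10
Reactants: 13 N-methoxy-N-methyl-3-oxobutanamide, 12 tert-butyl (R)-5-iodo-3-methylpentanoate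
Product: 14 tert-butyl (3S)-6-[methoxy(methyl)carbamoyl]-3-methyl-7-oxooctanoate (both C6 epimers)
Conditions: K2CO3, DMF, 60 °C
Reagents that add atoms: none
Why: acetoacetic-type C-alkylation of the stabilised enolate with a primary iodide forms C9–C11, and the new α-stereocenter is of no consequence because it becomes sp2 in step 11.

Step 11
Reactants: 14 tert-butyl (3S)-6-[methoxy(methyl)carbamoyl]-3-methyl-7-oxooctanoate
Product: 15 tert-butyl (3S,6E)-6-[methoxy(methyl)carbamoyl]-3-methyl-7-(tosyloxy)oct-6-enoate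
Conditions: TsCl, N-methylimidazole, Et3N, MeCN, 0 °C to rt
Reagents that add atoms: 4-methylbenzenesulfonyl chloride Cc1ccc(cc1)S(Cl)(=O)=O
Why: stereoselective enol sulfonylation under non-chelating amine conditions (N-sulfonylimidazolium as sulfonyl donor), which should place OTs anti to the amide carbonyl and so fix the C9=C10 geometry as E.

Step 12
Reactants: 8 (S)-tert-butyl[(2-ethenyl-5-iodo-2-methylpentyl)oxy]dimethylsilane, 15 tert-butyl (3S,6E)-6-[methoxy(methyl)carbamoyl]-3-methyl-7-(tosyloxy)oct-6-enoate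
Product: 17 tert-butyl (3S,6E,11S)-11-{[(tert-butyldimethylsilyl)oxy]methyl}-6-[methoxy(methyl)carbamoyl]-3,7,11-trimethyltrideca-6,12-dienoate, via alkylzinc iodide 16 (not isolated)
Conditions: Zn dust (activated with BrCH2CH2Br and Me3SiCl), LiCl, THF, 40 °C; then 15, Pd(OAc)2 (5 mol%), SPhos (10 mol%), THF, 50 °C
Reagents that add atoms: none
Why: Negishi sp3–sp2 coupling with retention at the alkenyl tosylate forms C1–C10 and the tetrasubstituted alkene with C1 trans to C8, the alkylzinc tolerating amide, ester and silyl ether.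

Step 13
Reactants: 17 tert-butyl (3S,6E,11S)-11-{[(tert-butyldimethylsilyl)oxy]methyl}-6-[methoxy(methyl)carbamoyl]-3,7,11-trimethyltrideca-6,12-dienoate
Product: 18 tert-butyl (3S,6E,11S)-6-acetyl-11-{[(tert-butyldimethylsilyl)oxy]methyl}-3,7,11-trimethyltrideca-6,12-dienoate
Conditions: MeMgBr, THF, 0 °C to rt
Reagents that add atoms: methylmagnesium bromide C[Mg]Br
Why: Weinreb ketone synthesis, the chelated tetrahedral intermediate stopping at the methyl ketone (C7–C8) while the tert-butyl ester resists the Grignard reagent.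

Step 14
Reactants: 18 tert-butyl (3S,6E,11S)-6-acetyl-11-{[(tert-butyldimethylsilyl)oxy]methyl}-3,7,11-trimethyltrideca-6,12-dienoate
Product: 19 tert-butyl (3S,6E,11S,12E)-6-acetyl-11-{[(tert-butyldimethylsilyl)oxy]methyl}-3,7,11-trimethyl-14-oxotetradeca-6,12-dienoate
Conditions: (E)-crotonaldehyde (5 equiv), second-generation Hoveyda–Grubbs catalyst RuCl2(H2IMes)(=CH-C6H4-2-OiPr) (10 mol%), CH2Cl2, 40 °C
Reagents that add atoms: (E)-but-2-enal C/C=C/C=O
Why: olefin cross-metathesis of the terminal vinyl group with an electron-poor partner should give the (E)-enal, the tetrasubstituted enone alkene being inert to the catalyst.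

Step 15
Reactants: 19 tert-butyl (3S,6E,11S,12E)-6-acetyl-11-{[(tert-butyldimethylsilyl)oxy]methyl}-3,7,11-trimethyl-14-oxotetradeca-6,12-dienoate
Product: 20 tert-butyl (3S,6E,11S,12E)-11-{[(tert-butyldimethylsilyl)oxy]methyl}-6-{1-[(tert-butyldimethylsilyl)oxy]ethenyl}-3,7,11-trimethyl-14-oxotetradeca-6,12-dienoate
Conditions: TBSOTf, Et3N, CH2Cl2, −78 to 0 °C; non-aqueous work-up (pentane, basic alumina)
Reagents that add atoms: tert-butyldimethylsilyl trifluoromethanesulfonate CC(C)(C)[Si](C)(C)OS(=O)(=O)C(F)(F)F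
Why: soft enolisation, kinetic deprotonation of the O-silylated methyl ketone at C7 giving the cross-conjugated 2-silyloxy diene, while the enal has no enolisable hydrogen (C4 is quaternary).

Step 16
Reactants: 20 tert-butyl (3S,6E,11S,12E)-11-{[(tert-butyldimethylsilyl)oxy]methyl}-6-{1-[(tert-butyldimethylsilyl)oxy]ethenyl}-3,7,11-trimethyl-14-oxotetradeca-6,12-dienoate
Product: 21 tert-butyl (13S)-8,18-bis[(tert-butyldimethylsilyl)oxy]-6-formyl-17-nor-ent-labd-8-en-15-oate (trans-fused, formyl group on C6 equatorial and cis to H5)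
Conditions: Me2AlCl (1.5 equiv), CH2Cl2 (0.01 M), −78 to −20 °C
Reagents that add atoms: none
Why: Lewis-acid-promoted intramolecular Diels–Alder reaction (closest known type: aluminium-promoted cyclisation of (E)-deca-2,7,9-trienals): Me2AlCl binds the formyl oxygen and the enal C5=C6 adds suprafacially to the 2-silyloxy diene C7=C8–C9=C10 in a concerted asynchronous transition state, forming C6–C7 and C5–C10 together. Ring B closes as the cyclohexene of the [4+2] addition and ring A as the fused six-membered ring spanned by the C1–C3/C4 tether (type 1 mode, tether on the diene terminus C10), the tether enforcing the regiochemistry against the electronic bias of the silyloxy group. C10 and C5 are set trans by the diene geometry (tether outside, C20 inside, fixed in steps 11 and 12) together with the endo position of the coordinated formyl group, the alternative exo mode forcing the quaternary C4 under the diene; C6 is set by the (E)-enal geometry and is deleted in step 17. The absolute sense comes from C4: the bulky CH2OTBS arm lies anti to the forming C5–C10 bond (Felkin-type, future equatorial C18) and the methyl takes the position next to C20, which exposes one dienophile face. The step therefore needs endo and facial selectivity and an intact silyl enol ether, which low temperature, high dilution and an aprotic Lewis acid should secure.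

Step 17
Reactants: 21 tert-butyl (13S)-8,18-bis[(tert-butyldimethylsilyl)oxy]-6-formyl-17-nor-ent-labd-8-en-15-oate
Product: 22 tert-butyl (13S)-8,18-bis[(tert-butyldimethylsilyl)oxy]-17-nor-ent-labd-8-en-15-oate
Conditions: RhCl(PPh3)3 (1.1 equiv), toluene, 110 °C
Reagents that add atoms: none
Why: Tsuji–Wilkinson decarbonylation (formyl C–H oxidative addition, CO extrusion, C–H reductive elimination) removes the activating carbon and leaves C6 as CH2, so its configuration is irrelevant.

Step 18
Reactants: 22 tert-butyl (13S)-8,18-bis[(tert-butyldimethylsilyl)oxy]-17-nor-ent-labd-8-en-15-oate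
Product: 23 (13S)-18-hydroxy-8-oxo-17-nor-ent-labdan-15-oic acid
Conditions: CF3CO2H/CH2Cl2/H2O (9:9:2), 0 °C to rt; aqueous NaHCO3, then mild acid work-up
Reagents that add atoms: none
Why: one acidic solvolysis hydrolyses the silyl enol ether to the C8 ketone, cleaves the primary TBS ether and the tert-butyl ester, and sets C9 by protonation anti to the axial C20 methyl, giving the equatorial side chain that is also the thermodynamic epimer.

Step 19
Reactants: 23 (13S)-18-hydroxy-8-oxo-17-nor-ent-labdan-15-oic acid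
Product: 24 (13S)-18-hydroxy-ent-labd-8(17)-en-15-oic acid
Conditions: Ph3PCH3Br (6 equiv), KOtBu (6 equiv), toluene, 80 °C; acidic work-up
Reagents that add atoms: methyltriphenylphosphonium bromide C[P+](c1ccccc1)(c1ccccc1)c1ccccc1.[Br-]
Why: Wittig methylenation of the hindered C8 ketone with excess ylide (carboxylate and alkoxide are spectators) installs C8=C17, any enolisation at C9 returning to the equatorial epimer.

Step 20
Reactants: 24 (13S)-18-hydroxy-ent-labd-8(17)-en-15-oic acid, 25 Meldrum's acid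
Product: 26 (13S)-18-(carboxyacetoxy)-ent-labd-8(17)-en-15-oic acid
Conditions: toluene, 100 °C
Reagents that add atoms: none
Why: thermal alcoholysis of Meldrum's acid with loss of acetone acylates the neopentyl C18 hydroxyl to the malonic half ester under neutral conditions that spare the exocyclic alkene.

Step 21
Reactants: 26 (13S)-18-(carboxyacetoxy)-ent-labd-8(17)-en-15-oic acid, 27 4-hydroxybenzaldehyde
Product: 28 (4S,5S,9R,10S,13S)-18-[(E)-4-hydroxycinnamoyloxy]-ent-labd-8(17)-en-15-oic acid (CNP0389065.1)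
Conditions: pyridine, piperidine (cat.), 70 °C
Reagents that add atoms: none
Why: Knoevenagel–Doebner condensation of the malonic half ester with decarboxylation should give the (E)-4-hydroxycinnamate directly, so the phenol needs no protecting group and the C15 acid stays free.

Compound list
1 | geraniol, (E)-3,7-dimethylocta-2,6-dien-1-ol | CC(C)=CCC/C(C)=C/CO | starting material
2 | (2R,3R)-2,3-epoxygeraniol | OC[C@H]1O[C@]1(C)CCC=C(C)C | intermediate
3 | TBS ether of (2R,3R)-2,3-epoxygeraniol | CC(C)(C)[Si](C)(C)OC[C@H]1O[C@]1(C)CCC=C(C)C | intermediate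
4 | (R)-2-{[(tert-butyldimethylsilyl)oxy]methyl}-2,6-dimethylhept-5-enal | O=C[C@@](C)(CO[Si](C)(C)C(C)(C)C)CCC=C(C)C | intermediate
5 | (S)-tert-butyl[(2-ethenyl-2,6-dimethylhept-5-en-1-yl)oxy]dimethylsilane | C=C[C@@](C)(CO[Si](C)(C)C(C)(C)C)CCC=C(C)C | intermediate
6 | (S)-4-{[(tert-butyldimethylsilyl)oxy]methyl}-4-methylhex-5-enal (not isolated) | C=C[C@@](C)(CO[Si](C)(C)C(C)(C)C)CCC=O | intermediate
7 | (S)-4-{[(tert-butyldimethylsilyl)oxy]methyl}-4-methylhex-5-en-1-ol | C=C[C@@](C)(CO[Si](C)(C)C(C)(C)C)CCCO | intermediate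
8 | (S)-tert-butyl[(2-ethenyl-5-iodo-2-methylpentyl)oxy]dimethylsilane | C=C[C@@](C)(CO[Si](C)(C)C(C)(C)C)CCCI | intermediate
9 | (R)-methyl hydrogen 3-methylglutarate, (R)-5-methoxy-3-methyl-5-oxopentanoic acid | COC(=O)C[C@H](C)CC(=O)O | starting material
10 | 1-tert-butyl 5-methyl (S)-3-methylpentanedioate | COC(=O)C[C@H](C)CC(=O)OC(C)(C)C | intermediate
11 | tert-butyl (S)-5-hydroxy-3-methylpentanoate | OCC[C@H](C)CC(=O)OC(C)(C)C | intermediate
12 | tert-butyl (R)-5-iodo-3-methylpentanoate | ICC[C@H](C)CC(=O)OC(C)(C)C | intermediate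
13 | N-methoxy-N-methyl-3-oxobutanamide | CC(=O)CC(=O)N(C)OC | starting material
14 | tert-butyl (3S)-6-[methoxy(methyl)carbamoyl]-3-methyl-7-oxooctanoate (both C6 epimers) | CC(=O)C(CC[C@H](C)CC(=O)OC(C)(C)C)C(=O)N(C)OC | intermediate
15 | tert-butyl (3S,6E)-6-[methoxy(methyl)carbamoyl]-3-methyl-7-(tosyloxy)oct-6-enoate | C/C(OS(=O)(=O)c1ccc(C)cc1)=C(/CC[C@H](C)CC(=O)OC(C)(C)C)C(=O)N(C)OC | intermediate
16 | alkylzinc iodide from 8, {(S)-4-{[(tert-butyldimethylsilyl)oxy]methyl}-4-methylhex-5-en-1-yl}zinc iodide (not isolated) | C=C[C@@](C)(CO[Si](C)(C)C(C)(C)C)CCC[Zn]I | intermediate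
17 | tert-butyl (3S,6E,11S)-11-{[(tert-butyldimethylsilyl)oxy]methyl}-6-[methoxy(methyl)carbamoyl]-3,7,11-trimethyltrideca-6,12-dienoate | C/C(CCC[C@](C)(CO[Si](C)(C)C(C)(C)C)C=C)=C(/CC[C@H](C)CC(=O)OC(C)(C)C)C(=O)N(C)OC | intermediate
18 | tert-butyl (3S,6E,11S)-6-acetyl-11-{[(tert-butyldimethylsilyl)oxy]methyl}-3,7,11-trimethyltrideca-6,12-dienoate | C/C(CCC[C@](C)(CO[Si](C)(C)C(C)(C)C)C=C)=C(/CC[C@H](C)CC(=O)OC(C)(C)C)C(C)=O | intermediate
19 | tert-butyl (3S,6E,11S,12E)-6-acetyl-11-{[(tert-butyldimethylsilyl)oxy]methyl}-3,7,11-trimethyl-14-oxotetradeca-6,12-dienoate | C/C(CCC[C@](C)(CO[Si](C)(C)C(C)(C)C)/C=C/C=O)=C(/CC[C@H](C)CC(=O)OC(C)(C)C)C(C)=O | intermediate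
20 | tert-butyl (3S,6E,11S,12E)-11-{[(tert-butyldimethylsilyl)oxy]methyl}-6-{1-[(tert-butyldimethylsilyl)oxy]ethenyl}-3,7,11-trimethyl-14-oxotetradeca-6,12-dienoate | C/C(CCC[C@](C)(CO[Si](C)(C)C(C)(C)C)/C=C/C=O)=C(/CC[C@H](C)CC(=O)OC(C)(C)C)C(=C)O[Si](C)(C)C(C)(C)C | intermediate
21 | tert-butyl (13S)-8,18-bis[(tert-butyldimethylsilyl)oxy]-6-formyl-17-nor-ent-labd-8-en-15-oate (trans-fused; C6 formyl equatorial, cis to H5) | CC(C)(C)[Si](C)(C)OC1=C(CC[C@H](C)CC(=O)OC(C)(C)C)[C@]2(C)CCC[C@](C)(CO[Si](C)(C)C(C)(C)C)[C@H]2[C@H](C=O)C1 | intermediate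
22 | tert-butyl (13S)-8,18-bis[(tert-butyldimethylsilyl)oxy]-17-nor-ent-labd-8-en-15-oate | CC(C)(C)[Si](C)(C)OC1=C(CC[C@H](C)CC(=O)OC(C)(C)C)[C@]2(C)CCC[C@](C)(CO[Si](C)(C)C(C)(C)C)[C@H]2CC1 | intermediate
23 | (13S)-18-hydroxy-8-oxo-17-nor-ent-labdan-15-oic acid | O=C1CC[C@@H]2[C@@](C)(CO)CCC[C@@]2(C)[C@@H]1CC[C@H](C)CC(=O)O | intermediate
24 | (13S)-18-hydroxy-ent-labd-8(17)-en-15-oic acid | C=C1CC[C@@H]2[C@@](C)(CO)CCC[C@@]2(C)[C@@H]1CC[C@H](C)CC(=O)O | intermediate
25 | Meldrum's acid, 2,2-dimethyl-1,3-dioxane-4,6-dione | CC1(C)OC(=O)CC(=O)O1 | starting material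
26 | (13S)-18-(carboxyacetoxy)-ent-labd-8(17)-en-15-oic acid | C=C1CC[C@@H]2[C@@](C)(COC(=O)CC(=O)O)CCC[C@@]2(C)[C@@H]1CC[C@H](C)CC(=O)O | intermediate
27 | 4-hydroxybenzaldehyde | O=Cc1ccc(O)cc1 | starting material
28 | (4S,5S,9R,10S,13S)-18-[(E)-4-hydroxycinnamoyloxy]-ent-labd-8(17)-en-15-oic acid (CNP0389065.1) | C=C1CC[C@@H]2[C@@](C)(COC(=O)/C=C/c3ccc(O)cc3)CCC[C@@]2(C)[C@@H]1CC[C@H](C)CC(=O)O | target

Total step count: 21. Longest linear sequence: 16 steps (steps 1–6 and 12–21, from geraniol); steps 7–9 and 10–11 are side branches.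

Steps most likely to fail

1. Step 16 (key step). The cycloaddition may be slow at the fully substituted diene terminus C10, with competing loss of the silyl enol ether. The relay from C4 may also discriminate too weakly between methyl and silyloxymethyl, eroding facial selectivity. The fallback puts a covalent chiral controller on the dienophile and sets out from 18. Cross-metathesis of 18 with (R)-3-acryloyl-4-benzyl-oxazolidin-2-one (same ruthenium catalyst) would give the (E)-N-enoyl oxazolidinone F1. TBSOTf/Et3N would then give the silyloxy diene F2. Me2AlCl (CH2Cl2, −30 °C) would chelate the imide, whose benzyl group should shield the Si face of C5/C6, so the auxiliary-controlled intramolecular Diels–Alder reaction on the Re face would give the cycloadduct F3. LiOH/H2O2 would release the C6 carboxylic acid F4. The acid would be converted with N-hydroxypyridine-2-thione and dicyclohexylcarbodiimide into the thiohydroxamate ester F5. Barton decarboxylation of F5 (t-BuSH, visible light) would return the route at 22.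

2. Step 14. The vinyl group sits on a quaternary carbon next to a bulky silyl ether, so cross-metathesis may stall and the catalyst may decompose before turnover. The fallback replaces metathesis by carbonyl olefination and sets out from 18. Oxidative cleavage of the vinyl group (OsO4 cat., NaIO4, 2,6-lutidine, dioxane/H2O) would give the α-quaternary aldehyde F6; the electron-poor tetrasubstituted enone alkene should not react. A Wittig reaction of F6 with Ph3P=CHCHO (toluene, 80 °C), selective for the aldehyde over the methyl ketone, would return the route at 19.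

3. Step 11. The E-selective enol sulfonylation is established for β-keto esters; on the amide-type dicarbonyl the E/Z control may be incomplete, which would scramble the C9=C10 geometry that the key step depends on. The fallback builds the alkene by syn-carbometalation and sets out from 8. But-2-ynoic acid would be converted (N,O-dimethylhydroxylamine hydrochloride, carbodiimide) into N-methoxy-N-methylbut-2-ynamide F7. Iodide 8 would be turned into its organocopper reagent (t-BuLi, Et2O, −78 °C; CuBr·SMe2). Syn-addition of this reagent to F7 at −78 °C and an iodine quench would give the (Z)-α-iodo enamide F8, with C1 and iodine cis. Negishi coupling of F8 with the alkylzinc iodide F9 (from 12, Zn, LiCl; Pd(OAc)2, SPhos) would return the route at 17, replacing steps 10–12.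

Further compounds
F1 | step 16 | tert-butyl (3S,6E,11S,12E)-6-acetyl-14-[(R)-4-benzyl-2-oxooxazolidin-3-yl]-11-{[(tert-butyldimethylsilyl)oxy]methyl}-3,7,11-trimethyl-14-oxotetradeca-6,12-dienoate | C/C(CCC[C@](C)(CO[Si](C)(C)C(C)(C)C)/C=C/C(=O)N1[C@H](Cc2ccccc2)COC1=O)=C(/CC[C@H](C)CC(=O)OC(C)(C)C)C(C)=O
F2 | step 16 | silyloxy diene of F1 (1-[(tert-butyldimethylsilyl)oxy]ethenyl in place of acetyl) | C/C(CCC[C@](C)(CO[Si](C)(C)C(C)(C)C)/C=C/C(=O)N1[C@H](Cc2ccccc2)COC1=O)=C(/CC[C@H](C)CC(=O)OC(C)(C)C)C(=C)O[Si](C)(C)C(C)(C)C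
F3 | step 16 | cycloadduct with the C6 acyl oxazolidinone, tert-butyl (13S)-6-{[(R)-4-benzyl-2-oxooxazolidin-3-yl]carbonyl}-8,18-bis[(tert-butyldimethylsilyl)oxy]-17-nor-ent-labd-8-en-15-oate | CC(C)(C)[Si](C)(C)OC1=C(CC[C@H](C)CC(=O)OC(C)(C)C)[C@]2(C)CCC[C@](C)(CO[Si](C)(C)C(C)(C)C)[C@H]2[C@H](C(=O)N3[C@H](Cc4ccccc4)COC3=O)C1
F4 | step 16 | C6 carboxylic acid, (13S)-15-tert-butoxy-8,18-bis[(tert-butyldimethylsilyl)oxy]-15-oxo-17-nor-ent-labd-8-ene-6-carboxylic acid | CC(C)(C)[Si](C)(C)OC1=C(CC[C@H](C)CC(=O)OC(C)(C)C)[C@]2(C)CCC[C@](C)(CO[Si](C)(C)C(C)(C)C)[C@H]2[C@H](C(=O)O)C1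
F5 | step 16 | thiohydroxamate (2-thioxopyridin-1-yl) ester of F4 | CC(C)(C)[Si](C)(C)OC1=C(CC[C@H](C)CC(=O)OC(C)(C)C)[C@]2(C)CCC[C@](C)(CO[Si](C)(C)C(C)(C)C)[C@H]2[C@H](C(=O)On3ccccc3=S)C1
F6 | step 14 | tert-butyl (3S,6E,11R)-6-acetyl-11-{[(tert-butyldimethylsilyl)oxy]methyl}-3,7,11-trimethyl-12-oxododec-6-enoate | C/C(CCC[C@](C)(CO[Si](C)(C)C(C)(C)C)C=O)=C(/CC[C@H](C)CC(=O)OC(C)(C)C)C(C)=O
F7 | step 11 | N-methoxy-N-methylbut-2-ynamide | CC#CC(=O)N(C)OC
F8 | step 11 | (S,Z)-7-{[(tert-butyldimethylsilyl)oxy]methyl}-2-iodo-N-methoxy-N,3,7-trimethylnona-2,8-dienamide | C/C(CCC[C@](C)(CO[Si](C)(C)C(C)(C)C)C=C)=C(/I)C(=O)N(C)OC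
F9 | step 11 | [(R)-5-tert-butoxy-3-methyl-5-oxopentyl]zinc iodide | I[Zn]CC[C@H](C)CC(=O)OC(C)(C)C
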